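**Strategy.** The cyclohexane ring is cut across the CH2–CHBr bond and the bond between the side-chain-bearing CH and the CMe2 carbon, a Diels–Alder disconnection. It exploits the ring CHBr that is flanked by the quaternary CMe2 carbon, a bromide out of reach of substitution chemistry: the bromine enters as the vinylic bromine of (E)-3-bromo-2-methylacrolein, whose formyl group later becomes the second methyl. A chiral oxazaborolidinium catalyst joins this enal to a linalool-derived 2-silyloxydiene that carries a trimethylsilylmethyl group, closing the ring and setting both stereocentres flanking CMe2 in one operation. The cyclohexene allylsilane that remains is finally converted by bromodesilylation into the exocyclic methylene and the axial allylic bromide.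

Key step: step 8

Remark: (S)-(+)-linalool of high enantiomeric purity is taken as commercially available and is the source of the carbinol centre.

**Step 1**
Reactants: 1 (S)-(+)-linalool
Product: 2 triethyl{[(3S)-3,7-dimethylocta-1,6-dien-3-yl]oxy}silane
Conditions: TESOTf, 2,6-lutidine, CH2Cl2, −78 to 0 °C
Reagents that add atoms: triethylsilyl trifluoromethanesulfonate, CC[Si](CC)(CC)OS(=O)(=O)C(F)(F)F
Why: Silyl ether formation with a silyl triflate is reliable for the hindered tertiary alcohol, leaves the stereocentre untouched and blocks later oxa-Michael closure and bromoetherification by the hydroxyl group.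

**Step 2**
Reactants: 2 triethyl{[(3S)-3,7-dimethylocta-1,6-dien-3-yl]oxy}silane
Product: 4 (4S)-4-methyl-4-[(triethylsilyl)oxy]hex-5-enal, via secondary ozonide 3 (not isolated)
Conditions: O3, CH2Cl2, −78 °C, stopped at consumption of 2; then PPh3, −78 °C to rt
Reagents that add atoms: ozone, [O-][O+]=O
Why: Ozonolysis with reductive work-up should be selective for the electron-rich trisubstituted alkene over the monosubstituted vinyl group next to the quaternary carbinol carbon, and no stereocentre is touched.

**Step 3**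
Reactants: 5 dimethyl (2-oxopropyl)phosphonate; 6 (iodomethyl)trimethylsilane
Product: 7 dimethyl [3-oxo-1-(trimethylsilyl)butan-2-yl]phosphonate (racemic)
Conditions: NaH, DMF, 0 to 50 °C
Reagents that add atoms: none
Why: C-Alkylation (SN2) of the sodium salt of the β-ketophosphonate by the primary α-silyl iodide installs the trimethylsilylmethyl group; the new stereocentre is racemic and disappears in step 4.

**Step 4**
Reactants: 4 (4S)-4-methyl-4-[(triethylsilyl)oxy]hex-5-enal; 7 dimethyl [3-oxo-1-(trimethylsilyl)butan-2-yl]phosphonate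
Product: 8 (3Z,7S)-7-methyl-7-[(triethylsilyl)oxy]-3-[(trimethylsilyl)methyl]nona-3,8-dien-2-one (alkyl chain trans to acetyl)
Conditions: Ba(OH)2, THF/H2O (40:1), rt
Reagents that add atoms: none
Why: Horner–Wadsworth–Emmons olefination under mild conditions should give the trisubstituted enone with the chain trans to the acetyl group, the thermodynamically preferred geometry free of allylic strain, without touching the carbinol centre.

**Step 5**
Reactants: 8 (3Z,7S)-7-methyl-7-[(triethylsilyl)oxy]-3-[(trimethylsilyl)methyl]nona-3,8-dien-2-one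
Product: 9 (3Z,7S)-7-methyl-7-[(triethylsilyl)oxy]-2-[(triisopropylsilyl)oxy]-3-[(trimethylsilyl)methyl]nona-1,3,8-triene
Conditions: TIPSOTf, Et3N, CH2Cl2, 0 °C
Reagents that add atoms: triisopropylsilyl trifluoromethanesulfonate, CC(C)[Si](C(C)C)(C(C)C)OS(=O)(=O)C(F)(F)F
Why: Soft enolisation (silyl dienol ether formation) deprotonates the methyl group, the only hydrogen-bearing position α to the carbonyl, and gives the 2-silyloxydiene with the trisubstituted alkene geometry unchanged.

**Step 6**
Reactants: 10 prop-2-yn-1-ol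
Product: 12 (2E)-3-bromo-2-methylprop-2-en-1-ol, via alkenylalane 11 (not isolated)
Conditions: AlMe3 (3 equiv), Cp2ZrCl2 (25 mol%), CH2Cl2, 0 °C to rt; then NBS, THF, −78 to 0 °C
Reagents that add atoms: trimethylaluminium, C[Al](C)C; N-bromosuccinimide, O=C1CCC(=O)N1Br
Why: Negishi carboalumination adds methyl and aluminium syn across the alkyne with aluminium at the terminus, and bromodealumination with retention fixes the E geometry of the vinyl bromide.

**Step 7**
Reactants: 12 (2E)-3-bromo-2-methylprop-2-en-1-ol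
Product: 13 (2E)-3-bromo-2-methylprop-2-enal
Conditions: MnO2, CH2Cl2, rt
Reagents that add atoms: none
Why: Allylic oxidation with manganese dioxide gives the enal without touching the vinyl bromide or its geometry.

**Step 8**
Reactants: 9 (3Z,7S)-7-methyl-7-[(triethylsilyl)oxy]-2-[(triisopropylsilyl)oxy]-3-[(trimethylsilyl)methyl]nona-1,3,8-triene; 13 (2E)-3-bromo-2-methylprop-2-enal
Product: 14 (1R,2R,6S)-6-bromo-1-methyl-2-{(3S)-3-methyl-3-[(triethylsilyl)oxy]pent-4-en-1-yl}-4-[(triisopropylsilyl)oxy]-3-[(trimethylsilyl)methyl]cyclohex-3-ene-1-carbaldehyde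
Conditions: (R)-3,3-diphenyl-1-(2-methylphenyl)tetrahydro-1H,3H-pyrrolo[1,2-c][1,3,2]oxazaborole (20 mol%), HNTf2 (16 mol%), CH2Cl2, −78 °C
Reagents that add atoms: none
Why: The protonated oxazaborolidine binds the formyl oxygen and the enal adds to the diene in a concerted, asynchronous Diels–Alder reaction, the closest known type being oxazaborolidinium-catalysed cycloadditions of 2-substituted acroleins with 2-silyloxydienes. The cyclohexene ring is closed by a suprafacial [4+2] union in which the diene CH2 terminus bonds to the CHBr carbon of the enal (the leading bond) and the chain-bearing diene CH bonds to the methyl- and formyl-bearing carbon. Regiochemistry is secured by the silyloxy group on the diene carbon next to the CH2 terminus, which makes that terminus the nucleophilic one and overrides the trimethylsilylmethyl group, with the terminal alkyl group reinforcing it. The relative configuration of the chain-bearing CH and the CHBr carbon follows from the defined alkene geometries (chain trans to the silyloxyvinyl unit in the diene, bromine trans to formyl in the enal) and an exo formyl group, as is usual for 2-substituted acroleins on bulky boron Lewis acids, so that methyl and bromine sit endo and bromine ends up cis to the side chain; the quaternary carbon is set too but loses its stereogenicity in step 9. The absolute configuration is under catalyst control, the (R)-catalyst being expected by the formyl C–H···O binding model to leave open the Re face at C2 of the enal, while the remote carbinol centre has no influence. The step needs regio-, exo- and facial selectivity and must outrun Mukaiyama-type aldol addition, which the bulky silyl group and the low temperature should secure.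

**Step 9**
Reactants: 14 (1R,2R,6S)-6-bromo-1-methyl-2-{(3S)-3-methyl-3-[(triethylsilyl)oxy]pent-4-en-1-yl}-4-[(triisopropylsilyl)oxy]-3-[(trimethylsilyl)methyl]cyclohex-3-ene-1-carbaldehyde
Product: 16 (3R,5S)-5-bromo-4,4-dimethyl-3-{(3S)-3-methyl-3-[(triethylsilyl)oxy]pent-4-en-1-yl}-1-[(triisopropylsilyl)oxy]-2-[(trimethylsilyl)methyl]cyclohex-1-ene, via tosylhydrazone 15 (not isolated)
Conditions: TsNHNH2, MgSO4, THF, 50 °C; then catecholborane, CHCl3, 0 °C; then NaOAc·3H2O, reflux
Reagents that add atoms: none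
Why: Tosylhydrazone formation, hydride delivery from catecholborane and loss of sulfinate and dinitrogen (a mild Wolff–Kishner-type deoxygenation) should turn the formyl group into methyl under near-neutral conditions that spare the silyl enol ether, the allylsilane and the bromide; the quaternary carbon becomes the non-stereogenic CMe2.

**Step 10**
Reactants: 16 (3R,5S)-5-bromo-4,4-dimethyl-3-{(3S)-3-methyl-3-[(triethylsilyl)oxy]pent-4-en-1-yl}-1-[(triisopropylsilyl)oxy]-2-[(trimethylsilyl)methyl]cyclohex-1-ene
Product: 17 (3R,5S)-5-bromo-4,4-dimethyl-3-{(3S)-3-methyl-3-[(triethylsilyl)oxy]pent-4-en-1-yl}-2-[(trimethylsilyl)methyl]cyclohex-1-en-1-yl trifluoromethanesulfonate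
Conditions: PhNTf2, CsF, DME, rt
Reagents that add atoms: N-phenylbis(trifluoromethanesulfonimide), O=S(=O)(N(c1ccccc1)S(=O)(=O)C(F)(F)F)C(F)(F)F
Why: Enol triflate formation: fluoride cleaves the silyl enol ether and the caesium enolate is O-triflated at once, which keeps the enolate regiochemistry and gives it no time for β-elimination of bromide.

**Step 11**
Reactants: 17 (3R,5S)-5-bromo-4,4-dimethyl-3-{(3S)-3-methyl-3-[(triethylsilyl)oxy]pent-4-en-1-yl}-2-[(trimethylsilyl)methyl]cyclohex-1-en-1-yl trifluoromethanesulfonate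
Product: 18 (4S,6R)-4-bromo-5,5-dimethyl-6-{(3S)-3-methyl-3-[(triethylsilyl)oxy]pent-4-en-1-yl}-1-[(trimethylsilyl)methyl]cyclohex-1-ene
Conditions: Pd(OAc)2 (5 mol%), PPh3 (10 mol%), HCO2H, Bu3N, DMF, 60 °C
Reagents that add atoms: none
Why: Palladium-catalysed formate reduction of the enol triflate (oxidative addition, formate exchange, decarboxylation, reductive elimination) replaces the triflate by hydrogen without moving the double bond and should leave the hindered secondary bromide untouched.

**Step 12**
Reactants: 18 (4S,6R)-4-bromo-5,5-dimethyl-6-{(3S)-3-methyl-3-[(triethylsilyl)oxy]pent-4-en-1-yl}-1-[(trimethylsilyl)methyl]cyclohex-1-ene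
Product: 19 {[(3S)-5-[(1S,3S,5S)-3,5-dibromo-2,2-dimethyl-6-methylidenecyclohexyl]-3-methylpent-1-en-3-yl]oxy}triethylsilane
Conditions: NBS, CH2Cl2, −78 °C
Reagents that add atoms: N-bromosuccinimide, O=C1CCC(=O)N1Br
Why: Electrophilic bromodesilylation (SE2′) of the allylsilane puts bromine on the ring CH and releases the exocyclic methylene; axial attack on the half-chair that holds the side chain and the existing bromine equatorial should place the new bromine axial, trans to both.

**Step 13**
Reactants: 19 {[(3S)-5-[(1S,3S,5S)-3,5-dibromo-2,2-dimethyl-6-methylidenecyclohexyl]-3-methylpent-1-en-3-yl]oxy}triethylsilane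
Product: 20 (3S)-5-[(1S,3S,5S)-3,5-dibromo-2,2-dimethyl-6-methylidenecyclohexyl]-3-methylpent-1-en-3-ol
Conditions: HF·pyridine, pyridine, THF, 0 °C
Reagents that add atoms: none
Why: Buffered fluoride desilylation cleaves the triethylsilyl ether of the tertiary alcohol under conditions mild enough for the secondary allylic bromide.

**Compound list**

1 | (S)-(+)-linalool, (3S)-3,7-dimethylocta-1,6-dien-3-ol | C=C[C@@](C)(O)CCC=C(C)C | starting material
2 | triethyl{[(3S)-3,7-dimethylocta-1,6-dien-3-yl]oxy}silane | C=C[C@@](C)(O[Si](CC)(CC)CC)CCC=C(C)C | intermediate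
3 | secondary ozonide, 3,3-dimethyl-5-{(3S)-3-methyl-3-[(triethylsilyl)oxy]pent-4-en-1-yl}-1,2,4-trioxolane | C=C[C@@](C)(O[Si](CC)(CC)CC)CCC1OOC(C)(C)O1 | intermediate (not isolated)
4 | (4S)-4-methyl-4-[(triethylsilyl)oxy]hex-5-enal | C=C[C@@](C)(O[Si](CC)(CC)CC)CCC=O | intermediate
5 | dimethyl (2-oxopropyl)phosphonate | COP(=O)(OC)CC(C)=O | starting material
6 | (iodomethyl)trimethylsilane | C[Si](C)(C)CI | starting material
7 | dimethyl [3-oxo-1-(trimethylsilyl)butan-2-yl]phosphonate (racemic) | COP(=O)(OC)C(C[Si](C)(C)C)C(C)=O | intermediate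
8 | (3Z,7S)-7-methyl-7-[(triethylsilyl)oxy]-3-[(trimethylsilyl)methyl]nona-3,8-dien-2-one | C=C[C@@](C)(O[Si](CC)(CC)CC)CC/C=C(\C[Si](C)(C)C)C(C)=O | intermediate
9 | (3Z,7S)-7-methyl-7-[(triethylsilyl)oxy]-2-[(triisopropylsilyl)oxy]-3-[(trimethylsilyl)methyl]nona-1,3,8-triene | C=C[C@@](C)(O[Si](CC)(CC)CC)CC/C=C(\C[Si](C)(C)C)C(=C)O[Si](C(C)C)(C(C)C)C(C)C | intermediate
10 | prop-2-yn-1-ol | C#CCO | starting material
11 | alkenylalane, dimethyl{(1E)-3-[(dimethylalumanyl)oxy]-2-methylprop-1-en-1-yl}alumane | C/C(CO[Al](C)C)=C\[Al](C)C | intermediate (not isolated)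
12 | (2E)-3-bromo-2-methylprop-2-en-1-ol | C/C(CO)=C\Br | intermediate
13 | (2E)-3-bromo-2-methylprop-2-enal | C/C(C=O)=C\Br | intermediate
14 | (1R,2R,6S)-6-bromo-1-methyl-2-{(3S)-3-methyl-3-[(triethylsilyl)oxy]pent-4-en-1-yl}-4-[(triisopropylsilyl)oxy]-3-[(trimethylsilyl)methyl]cyclohex-3-ene-1-carbaldehyde | C=C[C@@](C)(O[Si](CC)(CC)CC)CC[C@@H]1C(C[Si](C)(C)C)=C(O[Si](C(C)C)(C(C)C)C(C)C)C[C@H](Br)[C@@]1(C)C=O | intermediate
15 | (E)-tosylhydrazone of 14 | C=C[C@@](C)(O[Si](CC)(CC)CC)CC[C@@H]1C(C[Si](C)(C)C)=C(O[Si](C(C)C)(C(C)C)C(C)C)C[C@H](Br)[C@@]1(C)/C=N/NS(=O)(=O)c1ccc(C)cc1 | intermediate (not isolated)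
16 | (3R,5S)-5-bromo-4,4-dimethyl-3-{(3S)-3-methyl-3-[(triethylsilyl)oxy]pent-4-en-1-yl}-1-[(triisopropylsilyl)oxy]-2-[(trimethylsilyl)methyl]cyclohex-1-ene | C=C[C@@](C)(O[Si](CC)(CC)CC)CC[C@@H]1C(C[Si](C)(C)C)=C(O[Si](C(C)C)(C(C)C)C(C)C)C[C@H](Br)C1(C)C | intermediate
17 | (3R,5S)-5-bromo-4,4-dimethyl-3-{(3S)-3-methyl-3-[(triethylsilyl)oxy]pent-4-en-1-yl}-2-[(trimethylsilyl)methyl]cyclohex-1-en-1-yl trifluoromethanesulfonate | C=C[C@@](C)(O[Si](CC)(CC)CC)CC[C@@H]1C(C[Si](C)(C)C)=C(OS(=O)(=O)C(F)(F)F)C[C@H](Br)C1(C)C | intermediate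
18 | (4S,6R)-4-bromo-5,5-dimethyl-6-{(3S)-3-methyl-3-[(triethylsilyl)oxy]pent-4-en-1-yl}-1-[(trimethylsilyl)methyl]cyclohex-1-ene | C=C[C@@](C)(O[Si](CC)(CC)CC)CC[C@@H]1C(C[Si](C)(C)C)=CC[C@H](Br)C1(C)C | intermediate
19 | {[(3S)-5-[(1S,3S,5S)-3,5-dibromo-2,2-dimethyl-6-methylidenecyclohexyl]-3-methylpent-1-en-3-yl]oxy}triethylsilane | C=C[C@@](C)(O[Si](CC)(CC)CC)CC[C@@H]1C(=C)[C@@H](Br)C[C@H](Br)C1(C)C | intermediate
20 | (3S)-5-[(1S,3S,5S)-3,5-dibromo-2,2-dimethyl-6-methylidenecyclohexyl]-3-methylpent-1-en-3-ol | C=C[C@@](C)(O)CC[C@@H]1C(=C)[C@@H](Br)C[C@H](Br)C1(C)C | target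

**Step count.** Total: 13 steps. Longest linear sequence: 10 steps (1, 2, 4, 5, 8, 9, 10, 11, 12, 13).

**Steps most likely to fail**

1. Step 8. The formyl group may prefer the endo position, which would deliver bromine to the face opposite the side chain. The silyl dienol ether may also be consumed by Mukaiyama-type aldol addition or protodesilylation, and the facial sense may be opposite to that predicted (then the antipodal catalyst is used). The fallback sets out from 10 and comes back at 16. Copper-catalysed anti-carbomagnesiation of 10 (MeMgBr, CuI, THF) would give the chelated alkenylmagnesium alkoxide F1 (not isolated), bromination with NBS the (2Z)-3-bromo-2-methylprop-2-en-1-ol F2, and MnO2 oxidation the (2Z)-3-bromo-2-methylprop-2-enal F3, in which bromine is cis to the formyl group. Its cycloaddition with 9 under the conditions of step 8, but with the (S)-catalyst, would place formyl and bromine both endo and give the C1-epimeric adduct F4. The deoxygenation of step 9, through tosylhydrazone F5 (not isolated), should then convert F4 into 16.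

2. Step 12. The secondary allylic bromide may undergo 1,3-transposition to the primary allylic bromide during reaction or work-up, and the facial selectivity of electrophilic attack may be eroded. The fallback sets out from 16 and comes back at 19. NBS would brominate the silyl enol ether at the carbon bearing the silylmethyl group, and the resulting β-bromosilane would lose bromotrimethylsilane to give the α-methylene ketone F6. Luche reduction (NaBH4, CeCl3·7H2O, MeOH, −78 °C) should, by axial hydride delivery, give the equatorial allylic alcohol F7. Appel bromination (CBr4, PPh3, CH2Cl2, 0 °C) with inversion would then give the axial bromide 19.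

3. Step 9. Condensation at the hindered neopentyl aldehyde may be sluggish, and the silyl enol ether may hydrolyse during the sequence. The fallback sets out from 14 and comes back at 16. Reduction with NaBH4 (MeOH/THF, 0 °C) would give the neopentyl alcohol F8, triflation (Tf2O, 2,6-lutidine, CH2Cl2, −78 °C) the primary triflate F9, and hydride displacement with LiEt3BH (THF, −78 to 0 °C) the methyl compound 16.

**Further compounds**

F1 | step 8 | chelated alkenylmagnesium alkoxide, 4-methyl-2,5-dihydro-1,2-oxamagnesole | CC1=C[Mg]OC1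
F2 | step 8 | (2Z)-3-bromo-2-methylprop-2-en-1-ol | C/C(CO)=C/Br
F3 | step 8 | (2Z)-3-bromo-2-methylprop-2-enal | C/C(C=O)=C/Br
F4 | step 8 | (1S,2R,6S)-6-bromo-1-methyl-2-{(3S)-3-methyl-3-[(triethylsilyl)oxy]pent-4-en-1-yl}-4-[(triisopropylsilyl)oxy]-3-[(trimethylsilyl)methyl]cyclohex-3-ene-1-carbaldehyde | C=C[C@@](C)(O[Si](CC)(CC)CC)CC[C@@H]1C(C[Si](C)(C)C)=C(O[Si](C(C)C)(C(C)C)C(C)C)C[C@H](Br)[C@]1(C)C=O
F5 | step 8 | (E)-tosylhydrazone of F4 | C=C[C@@](C)(O[Si](CC)(CC)CC)CC[C@@H]1C(C[Si](C)(C)C)=C(O[Si](C(C)C)(C(C)C)C(C)C)C[C@H](Br)[C@]1(C)/C=N/NS(=O)(=O)c1ccc(C)cc1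
F6 | step 12 | (3R,5S)-5-bromo-4,4-dimethyl-2-methylidene-3-{(3S)-3-methyl-3-[(triethylsilyl)oxy]pent-4-en-1-yl}cyclohexan-1-one | C=C[C@@](C)(O[Si](CC)(CC)CC)CC[C@@H]1C(=C)C(=O)C[C@H](Br)C1(C)C
F7 | step 12 | (1R,3R,5S)-5-bromo-4,4-dimethyl-2-methylidene-3-{(3S)-3-methyl-3-[(triethylsilyl)oxy]pent-4-en-1-yl}cyclohexan-1-ol | C=C[C@@](C)(O[Si](CC)(CC)CC)CC[C@@H]1C(=C)[C@H](O)C[C@H](Br)C1(C)C
F8 | step 9 | [(1R,2R,6S)-6-bromo-1-methyl-2-{(3S)-3-methyl-3-[(triethylsilyl)oxy]pent-4-en-1-yl}-4-[(triisopropylsilyl)oxy]-3-[(trimethylsilyl)methyl]cyclohex-3-en-1-yl]methanol | C=C[C@@](C)(O[Si](CC)(CC)CC)CC[C@@H]1C(C[Si](C)(C)C)=C(O[Si](C(C)C)(C(C)C)C(C)C)C[C@H](Br)[C@@]1(C)CO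
F9 | step 9 | [(1R,2R,6S)-6-bromo-1-methyl-2-{(3S)-3-methyl-3-[(triethylsilyl)oxy]pent-4-en-1-yl}-4-[(triisopropylsilyl)oxy]-3-[(trimethylsilyl)methyl]cyclohex-3-en-1-yl]methyl trifluoromethanesulfonate | C=C[C@@](C)(O[Si](CC)(CC)CC)CC[C@@H]1C(C[Si](C)(C)C)=C(O[Si](C(C)C)(C(C)C)C(C)C)C[C@H](Br)[C@@]1(C)COS(=O)(=O)C(F)(F)F
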